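## Structural features

Kazinol E is a (2S)-flavan: a resorcinol-derived ring A (C4a, C5–C8, C8a) is fused to the dihydropyran ring C (O1, C2, C3, C4), and C2, the only stereocentre, carries the catechol ring B (C1'–C6'). Ring A is substituted at both positions that are ortho to one oxygen and para to the other: C4a (by C4 of ring C) and C6 (by the quaternary carbon of a 1,1-dimethylallyl group), with the free 7-OH next to that quaternary carbon and C8 lying between O1 and O7. Ring B is contiguously pentasubstituted (C1' bonded to C2, prenyl groups at C2' and C3', hydroxyls at C4' and C5'), so the C2' prenyl group flanks the stereocentre and only C6' carries hydrogen. C2 is a benzylic ether carbon whose aryl group has an oxygen para to it (O4'), so the C2–O1 bond ionises easily, which opens ring C and racemises C2 under acid and makes SN2 chemistry at this carbon unreliable. The three C5 units exclude hydrogenation, strong acid and electrophilic halogen late in the route; the ortho-prenylphenol (C3'/O4') and the ortho-(1,1-dimethylallyl)phenol (C6/O7) cyclise under acid, and the free catechol is oxidised in basic air. The real difficulty is therefore to create the hindered, ionisable C2–O1 stereocentre enantioselectively in the presence of the olefins, while three C5 units are placed regiospecifically, two side by side on ring B and one as a quaternary centre on ring A. The key step exploits the fact that C2–C3–C4 can be an allyl unit in an open precursor, with C2 as its aryl-substituted terminus and O1 as an incoming aryloxide, while C4a, the carbon that must later bond to C4, is the brominated carbon of commercial 4-bromoresorcinol.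

## Logic of the disconnections

17 ⇒ 16. The two O–Si bonds at O4' and O5' are cut. Fluoride cleavage is the only deprotection that needs neither acid nor hydrogen, so it is placed last. The demand is a buffered, oxygen-free fluoride step that leaves C2 and the three olefins alone.

16 ⇒ 14. The C6–C(quaternary) bond is cut and the C5 unit is returned to O7 as a prenyl ether. A [3,3] shift makes the quaternary benzylic carbon intramolecularly, inverts the allyl unit to the 1,1-dimethylallyl form and frees the 7-OH in the same event. No separate reagent for the reverse prenyl group is needed. The demand is migration to C6 and not to C8, and a product phenol that survives the heating.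

14 ⇒ 12. The C4–C4a bond of ring C is cut, which leaves an aryl bromide at C4a and a terminal vinyl group (C3=C4) on the C2 ether carbon. Ring C is thus closed by an sp3–sp2 coupling that never touches C2. The demand is hydroboration of the one monosubstituted olefin beside three trisubstituted ones, and a cyclisation that outruns loss of boron.

12 ⇒ 8 + 10 (key disconnection). The O1–C2 bond is cut between the two halves of the molecule, with C2 as the substituted terminus of an allyl electrophile and O1 as an aryloxide. The cut is made here because a metal-bound allyl unit lets a catalyst set C2 while the C–O bond forms, without an SN2 event at a para-oxygenated benzylic carbon. It reduces the target to two achiral aromatic pieces of comparable size. The demand is attack at the aryl-bearing terminus, O- and not C-allylation, and high facial control despite the ortho prenyl group at C2'.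

8 ⇒ 7 ⇒ 6 ⇒ 5. The carbonate C–O bond, the ester oxidation level and the C2=C3 double bond are removed in turn. This two-carbon extension of an aryl aldehyde is routine and E-selective, and it places the future C4 as the carbon bearing the leaving group. The demand is only chemoselective ester reduction beside isolated olefins.

5 ⇒ 4 ⇒ 3 ⇒ 2 ⇒ 1. Both aryl–CH2 bonds at C2' and C3' are cut back to aryl bromides, then the O–Si bonds, the O–CH3 bond and the C3'–Br bond. The adjacent prenyl groups are thereby tied to positions that are fixed by the directing effects of a vanillin. All halogenation and Lewis acid chemistry falls before any olefin exists. The demand is a twofold coupling at neighbouring, hindered carbons with linear (α) prenyl transfer.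

10 ⇒ 9. The O7–CH2 bond is cut. The prenyl group serves first as the O7 protecting group and later as the source of the C6 substituent, so no protecting-group exchange is needed on ring A. The demand is alkylation of the hydroxyl para to bromine and not of the one ortho to it.

## Other disconnections considered

Alternative 1: The first route that comes to mind cuts C2–C3 (aldol) and O1–C2 (oxa-Michael). In the forward sense 5 is condensed with 2-hydroxy-4-(prenyloxy)acetophenone A1 to the 2'-hydroxychalcone A2, which is cyclised enantioselectively to the flavanone A3, and the C4 carbonyl is then removed.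
- The stereocentre of A3 is β to a ketone and can revert to A2 by retro-oxa-Michael addition. No 5-hydroxyl is present to hold the ring closed.
- Deoxygenation of C4 costs at least two further steps, and the usual silane/strong acid reduction would protonate the trisubstituted olefins.
- The basic aldol conditions threaten aryl silyl ethers.
- The variant that reduces a ketone asymmetrically and closes ring C by Mitsunobu displacement needs an SN2 reaction at a para-oxygenated, ortho-substituted benzylic carbinol, where ionisation competes.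

The chosen plan sets C2 by a catalyst at a metal-bound allyl unit and reaches the flavan oxidation level directly.

Alternative 2: O1–C2 and C3–C4 are cut together. The forward step is a hetero-Diels–Alder reaction of the ortho-quinone methide A5 (from a salicyl alcohol precursor) with the styrene A4 (from 5 by methylenation), which gives the flavan skeleton A6 in one step.
- It is the shortest plan, but A5 has no substituent at the methide carbon and A4 no binding group, so a chiral catalyst has little to hold and A6 is expected as a racemate.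
- The asynchronous transition state has para-silyloxybenzyl cation character.
- The prenyl groups are trisubstituted, electron-rich olefins that are themselves dienophiles for A5, while the styrene of A4 is hindered by the ortho prenyl group.

The chosen plan gives up one step of convergence for catalyst control at C2 and for chemoselectivity.

Alternative 3: O1–C2 is cut as a dehydrogenative bond, by a biomimetic oxidative cyclisation of the 1,3-diarylpropane A7. The catechol is oxidised to the ortho-quinone, which tautomerises to the para-quinone methide A8, and the C8a hydroxyl adds 6-exo to the methide carbon to give 17 without protecting groups.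
- Enantiocontrol would have to come from a chiral acid or base pairing with A8. The product is a para-hydroxybenzyl aryl ether that can re-ionise to A8 under the same catalysis, so kinetic selectivity would be exposed to erosion.
- An oxidase of the vanillyl alcohol oxidase class could in principle form and trap A8 in a chiral pocket, but A7 lies far from the small 4-alkylphenols such enzymes accept.
- A7 needs a saturated three-carbon link between two fully decorated arenes, made without hydrogenation.

The chosen plan rests on a reaction type with an established stereochemical model.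

Key step: step 9

Remark on the chemistry: the (Sa,Sc,Sc) ligand is assumed to deliver the (S)-branched ether, by analogy with the accepted facial model for aryl-substituted allyl carbonates; its antipode would be used if the opposite sense were found. Flavan numbering (O1, C2–C4, C4a, C5–C8, C8a; ring B C1'–C6') is used throughout, and "prenyl" means 3-methylbut-2-en-1-yl.

## Route

Step 1
Reactants: 1 6-bromovanillin (2-bromo-4-hydroxy-5-methoxybenzaldehyde)
Product: 2 2,3-dibromo-4-hydroxy-5-methoxybenzaldehyde
Conditions: Br2 (1.05 equiv), AcOH, 20 °C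
Reagents that add atoms: bromine, BrBr
Why: Electrophilic aromatic bromination; the free phenol directs to its only open ortho position (the future C3'), as in the bromination of vanillin, and the position ortho to the aldehyde and meta to the hydroxyl does not compete.

Step 2
Reactants: 2 2,3-dibromo-4-hydroxy-5-methoxybenzaldehyde
Product: 3 2,3-dibromo-4,5-dihydroxybenzaldehyde
Conditions: AlCl3, pyridine, CH2Cl2, reflux; then aq. HCl
Reagents that add atoms: none
Why: Lewis acid-assisted O-demethylation of a guaiacol: aluminium chelates the ortho-hydroxy-methoxy pair and pyridine removes the methyl group by SN2 attack; it is done before any olefin is present and tolerates the aldehyde and aryl bromides.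

Step 3
Reactants: 3 2,3-dibromo-4,5-dihydroxybenzaldehyde
Product: 4 2,3-dibromo-4,5-bis(triisopropylsilyloxy)benzaldehyde
Conditions: i-Pr3SiOTf (2.5 equiv), 2,6-lutidine, CH2Cl2, 0 °C to rt
Reagents that add atoms: triisopropylsilyl trifluoromethanesulfonate, CC(C)[Si](OS(=O)(=O)C(F)(F)F)(C(C)C)C(C)C
Why: Silyl ether formation with the reactive triflate, needed for the hydroxyl flanked by bromine; triisopropylsilyl ethers should survive organometallic, hydride and aqueous base steps and leave with fluoride at the end, so no acid is needed on the finished flavan.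

Step 4
Reactants: 4 2,3-dibromo-4,5-bis(triisopropylsilyloxy)benzaldehyde
Product: 5 2,3-bis(3-methylbut-2-en-1-yl)-4,5-bis(triisopropylsilyloxy)benzaldehyde
Conditions: Bu3SnCH2CH=CMe2 (3 equiv), Pd(PPh3)4 (10 mol %), LiCl, DMF, 100 °C
Reagents that add atoms: tributyl(3-methylbut-2-en-1-yl)stannane, CCCC[Sn](CCCC)(CCCC)CC=C(C)C
Why: Twofold Stille coupling; oxidative addition is easiest at the bromide ortho to the aldehyde and then occurs at its neighbour, and with triphenylphosphine the allylpalladium intermediate equilibrates so that reductive elimination should give the less hindered linear (α) prenyl product; fluoride-free conditions spare the silyl ethers.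

Step 5
Reactants: 5 2,3-bis(3-methylbut-2-en-1-yl)-4,5-bis(triisopropylsilyloxy)benzaldehyde
Product: 6 ethyl (E)-3-[2,3-bis(3-methylbut-2-en-1-yl)-4,5-bis(triisopropylsilyloxy)phenyl]prop-2-enoate
Conditions: (EtO)2P(O)CH2CO2Et, NaH, THF, 0 °C to rt
Reagents that add atoms: triethyl phosphonoacetate, CCOC(=O)CP(=O)(OCC)OCC
Why: Horner–Wadsworth–Emmons olefination with a stabilised phosphonate, E-selective; it forms the bond that becomes C2–C3 of the flavan.

Step 6
Reactants: 6 ethyl (E)-3-[2,3-bis(3-methylbut-2-en-1-yl)-4,5-bis(triisopropylsilyloxy)phenyl]prop-2-enoate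
Product: 7 (E)-3-[2,3-bis(3-methylbut-2-en-1-yl)-4,5-bis(triisopropylsilyloxy)phenyl]prop-2-en-1-ol
Conditions: i-Bu2AlH (2.5 equiv), CH2Cl2, −78 °C; aq. potassium sodium tartrate
Reagents that add atoms: none
Why: 1,2-Reduction of the enoate to the allylic alcohol; isolated olefins and aryl silyl ethers are inert to the aluminium hydride at low temperature.

Step 7
Reactants: 7 (E)-3-[2,3-bis(3-methylbut-2-en-1-yl)-4,5-bis(triisopropylsilyloxy)phenyl]prop-2-en-1-ol
Product: 8 (E)-3-[2,3-bis(3-methylbut-2-en-1-yl)-4,5-bis(triisopropylsilyloxy)phenyl]prop-2-en-1-yl methyl carbonate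
Conditions: ClCO2Me, pyridine, CH2Cl2, 0 °C
Reagents that add atoms: methyl chloroformate, COC(=O)Cl
Why: Acylation of the primary allylic alcohol; the methyl carbonate is the standard leaving group for iridium-catalysed allylic substitution and is made under non-ionising conditions.

Step 8
Reactants: 9 4-bromoresorcinol (4-bromobenzene-1,3-diol)
Product: 10 2-bromo-5-(3-methylbut-2-en-1-yloxy)phenol
Conditions: NaH (2.1 equiv), DMF, 0 °C; then Me2C=CHCH2Br (1.0 equiv)
Reagents that add atoms: 1-bromo-3-methylbut-2-ene, CC(C)=CCBr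
Why: Williamson etherification of the dianion; of the two aryloxide sites the one para to bromine is the more basic and the less hindered, so the single equivalent of prenyl bromide should react there, and the dipolar aprotic solvent favours O- over C-alkylation.

Step 9
Reactants: 8 (E)-3-[2,3-bis(3-methylbut-2-en-1-yl)-4,5-bis(triisopropylsilyloxy)phenyl]prop-2-en-1-yl methyl carbonate; 10 2-bromo-5-(3-methylbut-2-en-1-yloxy)phenol
Product: 12 (S)-1-bromo-2-{1-[2,3-bis(3-methylbut-2-en-1-yl)-4,5-bis(triisopropylsilyloxy)phenyl]prop-2-en-1-yloxy}-4-(3-methylbut-2-en-1-yloxy)benzene, via lithium aryloxide 11 (not isolated)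
Conditions: 10, LiN(SiMe3)2, THF, 0 °C; then 8, [Ir(cod)Cl]2 (2 mol %), (Sa,Sc,Sc)-phosphoramidite L from 1,1'-bi-2-naphthol and bis[1-(2-methoxyphenyl)ethyl]amine (4 mol %), catalyst pre-activated with n-PrNH2 and freed of volatiles, THF, 30 °C
Reagents that add atoms: none
Why: The cyclometalated iridium phosphoramidite (monovalent iridium) ionises the carbonate of 8 with inversion to a (π-allyl) complex of trivalent iridium, CO2 and methoxide being lost, and the lithium aryloxide 11 attacks from outside, anti to the metal, at the aryl-bearing allyl terminus, so that the O1–C2 bond forms and the vinyl group C3=C4 is left behind. The closest known reaction type is the iridium-catalysed branched- and enantioselective allylic etherification of cinnamyl-type carbonates with alkali-metal aryloxides. No ring is closed here; the step joins the two halves at O1–C2 and leaves the terminal alkene and the C4a–Br bond placed for the six-membered closure of step 10. The configuration at C2 is controlled by the catalyst alone: the ligand decides which enantioface of the allyl unit is bound to iridium, and the aryloxide adds to the opposite face of the substituted terminus, the (Sa,Sc,Sc) ligand being assigned to the (S) ether. Branched selectivity is needed and is secured by the intrinsic preference of these catalysts for attack at the more substituted terminus, which the electron-rich ring B reinforces. O- over C-allylation of the ambident aryloxide is needed and is favoured by the hard lithium aryloxide in THF and by the blocked C4a position. Enantioselectivity with the ortho prenyl group on ring B is the demanding point, for which the ligand with 2-methoxyphenyl arms, suited to ortho-substituted cinnamyl substrates, is chosen. Because the bond forms at a metal-bound allyl unit and not by displacement at a free para-oxygenated benzylic carbon, the SN1 leakage that threatens C2 in substitution chemistry is avoided, provided the reaction is stopped at full conversion so that the product ether is not re-ionised.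

Step 10
Reactants: 12 (S)-1-bromo-2-{1-[2,3-bis(3-methylbut-2-en-1-yl)-4,5-bis(triisopropylsilyloxy)phenyl]prop-2-en-1-yloxy}-4-(3-methylbut-2-en-1-yloxy)benzene
Product: 14 (2S)-2-[2,3-bis(3-methylbut-2-en-1-yl)-4,5-bis(triisopropylsilyloxy)phenyl]-7-(3-methylbut-2-en-1-yloxy)chroman, via alkylborane 13 (not isolated)
Conditions: 9-BBN dimer, THF, 0 °C to rt; then Pd(dppf)Cl2 (5 mol %), aq. K3PO4, DMF–THF, 60 °C, 0.01 M
Reagents that add atoms: none
Why: Anti-Markovnikov hydroboration with the bulky borane, which should pick the single monosubstituted olefin over the three trisubstituted ones, followed by intramolecular B-alkyl Suzuki–Miyaura coupling that closes ring C at C4–C4a as a six-membered ring; boron sits 1,3 to the aryloxy group, so β-alkoxy elimination is impossible, and C2 is not involved, so its configuration is kept.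

Step 11
Reactants: 14 (2S)-2-[2,3-bis(3-methylbut-2-en-1-yl)-4,5-bis(triisopropylsilyloxy)phenyl]-7-(3-methylbut-2-en-1-yloxy)chroman
Product: 16 (2S)-2-[2,3-bis(3-methylbut-2-en-1-yl)-4,5-bis(triisopropylsilyloxy)phenyl]-6-(2-methylbut-3-en-2-yl)chroman-7-ol, via cyclohexadienone 15 (not isolated)
Conditions: PhNEt2, 190 °C, sealed tube, argon, short reaction time
Reagents that add atoms: none
Why: Aromatic Claisen rearrangement: the [3,3] shift of the O7 prenyl ether forms the quaternary carbon–C6 bond with allylic inversion, and tautomerisation of dienone 15 restores ring A as the 7-phenol; C6 should be preferred over C8 because C8 is crowded between O1 and O7 and because an oxygen donor meta to the ether directs migration to the position para to itself; the basic solvent suppresses acid-catalysed cyclisation of the product.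

Step 12
Reactants: 16 (2S)-2-[2,3-bis(3-methylbut-2-en-1-yl)-4,5-bis(triisopropylsilyloxy)phenyl]-6-(2-methylbut-3-en-2-yl)chroman-7-ol
Product: 17 kazinol E, (2S)-2-[4,5-dihydroxy-2,3-bis(3-methylbut-2-en-1-yl)phenyl]-6-(2-methylbut-3-en-2-yl)chroman-7-ol
Conditions: Bu4NF (2.5 equiv), AcOH (2.5 equiv), THF, 0 °C, argon
Reagents that add atoms: none
Why: Fluoride cleavage of the two aryl silyl ethers; the acetic acid buffer keeps the catechol protonated against air oxidation, and no acid strong enough to ionise C2–O1 or to cyclise the ortho-allylphenols is present.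

## Compound list

1 | 6-bromovanillin (2-bromo-4-hydroxy-5-methoxybenzaldehyde) | O=Cc1cc(OC)c(O)cc1Br | starting material
2 | 2,3-dibromo-4-hydroxy-5-methoxybenzaldehyde | O=Cc1cc(OC)c(O)c(Br)c1Br | intermediate
3 | 2,3-dibromo-4,5-dihydroxybenzaldehyde | O=Cc1cc(O)c(O)c(Br)c1Br | intermediate
4 | 2,3-dibromo-4,5-bis(triisopropylsilyloxy)benzaldehyde | O=Cc1cc(O[Si](C(C)C)(C(C)C)C(C)C)c(O[Si](C(C)C)(C(C)C)C(C)C)c(Br)c1Br | intermediate
5 | 2,3-bis(3-methylbut-2-en-1-yl)-4,5-bis(triisopropylsilyloxy)benzaldehyde | O=Cc1cc(O[Si](C(C)C)(C(C)C)C(C)C)c(O[Si](C(C)C)(C(C)C)C(C)C)c(CC=C(C)C)c1CC=C(C)C | intermediate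
6 | ethyl (E)-3-[2,3-bis(3-methylbut-2-en-1-yl)-4,5-bis(triisopropylsilyloxy)phenyl]prop-2-enoate | CCOC(=O)/C=C/c1cc(O[Si](C(C)C)(C(C)C)C(C)C)c(O[Si](C(C)C)(C(C)C)C(C)C)c(CC=C(C)C)c1CC=C(C)C | intermediate
7 | (E)-3-[2,3-bis(3-methylbut-2-en-1-yl)-4,5-bis(triisopropylsilyloxy)phenyl]prop-2-en-1-ol | OC/C=C/c1cc(O[Si](C(C)C)(C(C)C)C(C)C)c(O[Si](C(C)C)(C(C)C)C(C)C)c(CC=C(C)C)c1CC=C(C)C | intermediate
8 | (E)-3-[2,3-bis(3-methylbut-2-en-1-yl)-4,5-bis(triisopropylsilyloxy)phenyl]prop-2-en-1-yl methyl carbonate | COC(=O)OC/C=C/c1cc(O[Si](C(C)C)(C(C)C)C(C)C)c(O[Si](C(C)C)(C(C)C)C(C)C)c(CC=C(C)C)c1CC=C(C)C | intermediate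
9 | 4-bromoresorcinol (4-bromobenzene-1,3-diol) | Oc1ccc(Br)c(O)c1 | starting material
10 | 2-bromo-5-(3-methylbut-2-en-1-yloxy)phenol | CC(C)=CCOc1ccc(Br)c(O)c1 | intermediate
11 | lithium 2-bromo-5-(3-methylbut-2-en-1-yloxy)phenoxide | CC(C)=CCOc1ccc(Br)c([O-])c1.[Li+] | intermediate
12 | (S)-1-bromo-2-{1-[2,3-bis(3-methylbut-2-en-1-yl)-4,5-bis(triisopropylsilyloxy)phenyl]prop-2-en-1-yloxy}-4-(3-methylbut-2-en-1-yloxy)benzene | C=C[C@H](Oc1cc(OCC=C(C)C)ccc1Br)c1cc(O[Si](C(C)C)(C(C)C)C(C)C)c(O[Si](C(C)C)(C(C)C)C(C)C)c(CC=C(C)C)c1CC=C(C)C | intermediate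
13 | 9-{(3S)-3-[2-bromo-5-(3-methylbut-2-en-1-yloxy)phenoxy]-3-[2,3-bis(3-methylbut-2-en-1-yl)-4,5-bis(triisopropylsilyloxy)phenyl]propyl}-9-borabicyclo[3.3.1]nonane | B1(C2CCCC1CCC2)CC[C@H](Oc1cc(OCC=C(C)C)ccc1Br)c1cc(O[Si](C(C)C)(C(C)C)C(C)C)c(O[Si](C(C)C)(C(C)C)C(C)C)c(CC=C(C)C)c1CC=C(C)C | intermediate
14 | (2S)-2-[2,3-bis(3-methylbut-2-en-1-yl)-4,5-bis(triisopropylsilyloxy)phenyl]-7-(3-methylbut-2-en-1-yloxy)chroman | CC(C)=CCOc1ccc2c(c1)O[C@H](c1cc(O[Si](C(C)C)(C(C)C)C(C)C)c(O[Si](C(C)C)(C(C)C)C(C)C)c(CC=C(C)C)c1CC=C(C)C)CC2 | intermediate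
15 | (2S)-2-[2,3-bis(3-methylbut-2-en-1-yl)-4,5-bis(triisopropylsilyloxy)phenyl]-6-(2-methylbut-3-en-2-yl)-3,4-dihydro-2H-chromen-7(6H)-one (both C6 epimers) | C=CC(C)(C)C1C=C2CC[C@@H](c3cc(O[Si](C(C)C)(C(C)C)C(C)C)c(O[Si](C(C)C)(C(C)C)C(C)C)c(CC=C(C)C)c3CC=C(C)C)OC2=CC1=O | intermediate
16 | (2S)-2-[2,3-bis(3-methylbut-2-en-1-yl)-4,5-bis(triisopropylsilyloxy)phenyl]-6-(2-methylbut-3-en-2-yl)chroman-7-ol | C=CC(C)(C)c1cc2c(cc1O)O[C@H](c1cc(O[Si](C(C)C)(C(C)C)C(C)C)c(O[Si](C(C)C)(C(C)C)C(C)C)c(CC=C(C)C)c1CC=C(C)C)CC2 | intermediate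
17 | kazinol E, (2S)-2-[4,5-dihydroxy-2,3-bis(3-methylbut-2-en-1-yl)phenyl]-6-(2-methylbut-3-en-2-yl)chroman-7-ol | C=CC(C)(C)c1cc2c(cc1O)O[C@H](c1cc(O)c(O)c(CC=C(C)C)c1CC=C(C)C)CC2 | target

## Step count and least certain steps

Total step count: 12. Longest linear sequence: 11 (steps 1–7 and 9–12).

**Step 9 (key step).**
- What may go wrong: loss of enantiofacial control and of branched selectivity, because the ortho prenyl group crowds the allyl–iridium complex; re-ionisation of the doubly activated product ether by the catalyst, with racemisation and drift to the linear ether; C-allylation of the aryloxide.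
- Fallback: it sets out from 5 and comes back at 14, with the stereocentre set by ketone reduction and ring C closed at O1–C8a, so that no substitution occurs at C2. Addition of vinylmagnesium bromide to 5 (THF, −78 °C) gives racemic 1-[2,3-bis(3-methylbut-2-en-1-yl)-4,5-bis(triisopropylsilyloxy)phenyl]prop-2-en-1-ol F1. Heck arylation of this allylic alcohol with 2-bromo-1-iodo-4-(3-methylbut-2-en-1-yloxy)benzene F2 (from 3-bromo-4-iodophenol, prenyl bromide and K2CO3) under Pd(OAc)2, Bu4NCl, NaHCO3, DMF, 45 °C should couple at iodine and, by β-hydride elimination towards the carbinol, give the saturated ketone 3-[2-bromo-4-(3-methylbut-2-en-1-yloxy)phenyl]-1-[2,3-bis(3-methylbut-2-en-1-yl)-4,5-bis(triisopropylsilyloxy)phenyl]propan-1-one F3. Corey–Bakshi–Shibata reduction ((R)-Me-CBS oxazaborolidine, catecholborane, toluene, −78 °C; catecholborane is chosen because it spares the olefins) should give the (S)-alcohol (1S)-3-[2-bromo-4-(3-methylbut-2-en-1-yloxy)phenyl]-1-[2,3-bis(3-methylbut-2-en-1-yl)-4,5-bis(triisopropylsilyloxy)phenyl]propan-1-ol F4. Intramolecular palladium-catalysed C–O coupling (Pd(OAc)2, 2-(di-tert-butylphosphino)-1,1'-binaphthyl, Cs2CO3, toluene, 70 °C) then closes ring C with retention to 14.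

**Step 4.**
- What may go wrong: stalling of the second coupling at the bromide flanked by the new prenyl group and the silyl ether, with protodebromination; partial γ-transfer of the prenyl group to give the 1,1-dimethylallyl isomer.
- Fallback: it sets out from 4 and comes back at 5, and replaces palladium coupling by arylmetal allylation. Acetalisation (HC(OMe)3, cat. TsOH, MeOH) gives 2,3-dibromo-1-(dimethoxymethyl)-4,5-bis(triisopropylsilyloxy)benzene F5. Bromine–magnesium exchange next to the acetal (i-PrMgCl·LiCl, THF, −15 °C), transmetalation with CuBr·SMe2 and prenyl bromide give 3-bromo-1-(dimethoxymethyl)-2-(3-methylbut-2-en-1-yl)-4,5-bis(triisopropylsilyloxy)benzene F6. Bromine–lithium exchange of the remaining bromide (t-BuLi, THF, −78 °C), CuBr·SMe2 and prenyl bromide give 1-(dimethoxymethyl)-2,3-bis(3-methylbut-2-en-1-yl)-4,5-bis(triisopropylsilyloxy)benzene F7. Mild hydrolysis (pyridinium p-toluenesulfonate, acetone–water) returns 5.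

**Step 10.**
- What may go wrong: hydroboration of a prenyl olefin beside the vinyl group; slow oxidative addition into the electron-rich aryl bromide, so that protodeboronation or 1,3-elimination of the borate onto the benzylic ether carbon overtakes ring closure; palladium-mediated loss of the O7 prenyl group.
- Fallback: it sets out from 8 and comes back at 14, and avoids both the borane and zerovalent palladium. 2,4-Dihydroxybenzaldehyde is prenylated at the 4-hydroxyl (prenyl bromide, K2CO3, acetone) to 2-hydroxy-4-(3-methylbut-2-en-1-yloxy)benzaldehyde F8. Wittig methylenation (Ph3P=CH2, 2.2 equiv, THF) gives 5-(3-methylbut-2-en-1-yloxy)-2-vinylphenol F9. Iridium-catalysed etherification with 8 under the conditions of step 9 gives (S)-2-{1-[2,3-bis(3-methylbut-2-en-1-yl)-4,5-bis(triisopropylsilyloxy)phenyl]prop-2-en-1-yloxy}-4-(3-methylbut-2-en-1-yloxy)-1-vinylbenzene F10. Ring-closing metathesis of the two monosubstituted olefins (second-generation Grubbs catalyst, CH2Cl2, 40 °C, protected from light) gives (2S)-2-[2,3-bis(3-methylbut-2-en-1-yl)-4,5-bis(triisopropylsilyloxy)phenyl]-7-(3-methylbut-2-en-1-yloxy)-2H-chromene F11. Diimide (2-nitrobenzenesulfonylhydrazide, Et3N, CH2Cl2, rt) should reduce only the cis-disubstituted C3=C4 bond and return 14.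

**Step 11.**
- What may go wrong: insufficient regioselectivity, with migration to C8 between the two oxygens; abnormal Claisen rearrangement or cyclisation of the product phenol onto its vinyl group on prolonged heating.
- Fallback: it sets out from 8 and comes back at 17, and fixes C6 with a bromine atom instead of a sigmatropic preference. 4,6-Dibromoresorcinol is monosilylated (i-Pr3SiCl, imidazole, DMF) to 2,4-dibromo-5-(triisopropylsilyloxy)phenol F12. Etherification with 8 as in step 9 gives (S)-1,5-dibromo-2-{1-[2,3-bis(3-methylbut-2-en-1-yl)-4,5-bis(triisopropylsilyloxy)phenyl]prop-2-en-1-yloxy}-4-(triisopropylsilyloxy)benzene F13. Hydroboration and intramolecular Suzuki–Miyaura coupling as in step 10 should engage the bromide ortho to the ether oxygen, the only one within reach of boron, and give (2S)-6-bromo-2-[2,3-bis(3-methylbut-2-en-1-yl)-4,5-bis(triisopropylsilyloxy)phenyl]-7-(triisopropylsilyloxy)chroman F14. A γ-selective Suzuki–Miyaura coupling with prenylboronic acid pinacol ester (Pd(OAc)2, a bulky di-tert-butylbiarylphosphine that speeds reductive elimination from the γ-bound allyl, aq. K3PO4, MeCN) gives (2S)-2-[2,3-bis(3-methylbut-2-en-1-yl)-4,5-bis(triisopropylsilyloxy)phenyl]-6-(2-methylbut-3-en-2-yl)-7-(triisopropylsilyloxy)chroman F15. Desilylation as in step 12 then gives 17.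

## Further compounds

F1 | step 9 | racemic 1-[2,3-bis(3-methylbut-2-en-1-yl)-4,5-bis(triisopropylsilyloxy)phenyl]prop-2-en-1-ol | C=CC(O)c1cc(O[Si](C(C)C)(C(C)C)C(C)C)c(O[Si](C(C)C)(C(C)C)C(C)C)c(CC=C(C)C)c1CC=C(C)C
F2 | step 9 | 2-bromo-1-iodo-4-(3-methylbut-2-en-1-yloxy)benzene | CC(C)=CCOc1ccc(I)c(Br)c1
F3 | step 9 | 3-[2-bromo-4-(3-methylbut-2-en-1-yloxy)phenyl]-1-[2,3-bis(3-methylbut-2-en-1-yl)-4,5-bis(triisopropylsilyloxy)phenyl]propan-1-one | O=C(CCc1ccc(OCC=C(C)C)cc1Br)c1cc(O[Si](C(C)C)(C(C)C)C(C)C)c(O[Si](C(C)C)(C(C)C)C(C)C)c(CC=C(C)C)c1CC=C(C)C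
F4 | step 9 | (1S)-3-[2-bromo-4-(3-methylbut-2-en-1-yloxy)phenyl]-1-[2,3-bis(3-methylbut-2-en-1-yl)-4,5-bis(triisopropylsilyloxy)phenyl]propan-1-ol | O[C@@H](CCc1ccc(OCC=C(C)C)cc1Br)c1cc(O[Si](C(C)C)(C(C)C)C(C)C)c(O[Si](C(C)C)(C(C)C)C(C)C)c(CC=C(C)C)c1CC=C(C)C
F5 | step 4 | 2,3-dibromo-1-(dimethoxymethyl)-4,5-bis(triisopropylsilyloxy)benzene | COC(OC)c1cc(O[Si](C(C)C)(C(C)C)C(C)C)c(O[Si](C(C)C)(C(C)C)C(C)C)c(Br)c1Br
F6 | step 4 | 3-bromo-1-(dimethoxymethyl)-2-(3-methylbut-2-en-1-yl)-4,5-bis(triisopropylsilyloxy)benzene | COC(OC)c1cc(O[Si](C(C)C)(C(C)C)C(C)C)c(O[Si](C(C)C)(C(C)C)C(C)C)c(Br)c1CC=C(C)C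
F7 | step 4 | 1-(dimethoxymethyl)-2,3-bis(3-methylbut-2-en-1-yl)-4,5-bis(triisopropylsilyloxy)benzene | COC(OC)c1cc(O[Si](C(C)C)(C(C)C)C(C)C)c(O[Si](C(C)C)(C(C)C)C(C)C)c(CC=C(C)C)c1CC=C(C)C
F8 | step 10 | 2-hydroxy-4-(3-methylbut-2-en-1-yloxy)benzaldehyde | O=Cc1ccc(OCC=C(C)C)cc1O
F9 | step 10 | 5-(3-methylbut-2-en-1-yloxy)-2-vinylphenol | C=Cc1ccc(OCC=C(C)C)cc1O
F10 | step 10 | (S)-2-{1-[2,3-bis(3-methylbut-2-en-1-yl)-4,5-bis(triisopropylsilyloxy)phenyl]prop-2-en-1-yloxy}-4-(3-methylbut-2-en-1-yloxy)-1-vinylbenzene | C=C[C@H](Oc1cc(OCC=C(C)C)ccc1C=C)c1cc(O[Si](C(C)C)(C(C)C)C(C)C)c(O[Si](C(C)C)(C(C)C)C(C)C)c(CC=C(C)C)c1CC=C(C)C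
F11 | step 10 | (2S)-2-[2,3-bis(3-methylbut-2-en-1-yl)-4,5-bis(triisopropylsilyloxy)phenyl]-7-(3-methylbut-2-en-1-yloxy)-2H-chromene | CC(C)=CCOc1ccc2c(c1)O[C@H](c1cc(O[Si](C(C)C)(C(C)C)C(C)C)c(O[Si](C(C)C)(C(C)C)C(C)C)c(CC=C(C)C)c1CC=C(C)C)C=C2
F12 | step 11 | 2,4-dibromo-5-(triisopropylsilyloxy)phenol | Oc1cc(O[Si](C(C)C)(C(C)C)C(C)C)c(Br)cc1Br
F13 | step 11 | (S)-1,5-dibromo-2-{1-[2,3-bis(3-methylbut-2-en-1-yl)-4,5-bis(triisopropylsilyloxy)phenyl]prop-2-en-1-yloxy}-4-(triisopropylsilyloxy)benzene | C=C[C@H](Oc1cc(O[Si](C(C)C)(C(C)C)C(C)C)c(Br)cc1Br)c1cc(O[Si](C(C)C)(C(C)C)C(C)C)c(O[Si](C(C)C)(C(C)C)C(C)C)c(CC=C(C)C)c1CC=C(C)C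
F14 | step 11 | (2S)-6-bromo-2-[2,3-bis(3-methylbut-2-en-1-yl)-4,5-bis(triisopropylsilyloxy)phenyl]-7-(triisopropylsilyloxy)chroman | Brc1cc2c(cc1O[Si](C(C)C)(C(C)C)C(C)C)O[C@H](c1cc(O[Si](C(C)C)(C(C)C)C(C)C)c(O[Si](C(C)C)(C(C)C)C(C)C)c(CC=C(C)C)c1CC=C(C)C)CC2
F15 | step 11 | (2S)-2-[2,3-bis(3-methylbut-2-en-1-yl)-4,5-bis(triisopropylsilyloxy)phenyl]-6-(2-methylbut-3-en-2-yl)-7-(triisopropylsilyloxy)chroman | C=CC(C)(C)c1cc2c(cc1O[Si](C(C)C)(C(C)C)C(C)C)O[C@H](c1cc(O[Si](C(C)C)(C(C)C)C(C)C)c(O[Si](C(C)C)(C(C)C)C(C)C)c(CC=C(C)C)c1CC=C(C)C)CC2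
A1 | alternative 1 | 2-hydroxy-4-(3-methylbut-2-en-1-yloxy)acetophenone | CC(=O)c1ccc(OCC=C(C)C)cc1O
A2 | alternative 1 | (E)-1-[2-hydroxy-4-(3-methylbut-2-en-1-yloxy)phenyl]-3-[2,3-bis(3-methylbut-2-en-1-yl)-4,5-bis(triisopropylsilyloxy)phenyl]prop-2-en-1-one | O=C(/C=C/c1cc(O[Si](C(C)C)(C(C)C)C(C)C)c(O[Si](C(C)C)(C(C)C)C(C)C)c(CC=C(C)C)c1CC=C(C)C)c1ccc(OCC=C(C)C)cc1O
A3 | alternative 1 | (2S)-2-[2,3-bis(3-methylbut-2-en-1-yl)-4,5-bis(triisopropylsilyloxy)phenyl]-7-(3-methylbut-2-en-1-yloxy)chroman-4-one | O=C1C[C@@H](c3cc(O[Si](C(C)C)(C(C)C)C(C)C)c(O[Si](C(C)C)(C(C)C)C(C)C)c(CC=C(C)C)c3CC=C(C)C)Oc2cc(OCC=C(C)C)ccc21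
A4 | alternative 2 | 1-ethenyl-2,3-bis(3-methylbut-2-en-1-yl)-4,5-bis(triisopropylsilyloxy)benzene | C=Cc1cc(O[Si](C(C)C)(C(C)C)C(C)C)c(O[Si](C(C)C)(C(C)C)C(C)C)c(CC=C(C)C)c1CC=C(C)C
A5 | alternative 2 | 6-methylidene-3-(3-methylbut-2-en-1-yloxy)cyclohexa-2,4-dien-1-one | C=C1C=CC(OCC=C(C)C)=CC1=O
A6 | alternative 2 | racemic 2-[2,3-bis(3-methylbut-2-en-1-yl)-4,5-bis(triisopropylsilyloxy)phenyl]-7-(3-methylbut-2-en-1-yloxy)chroman | CC(C)=CCOc1ccc2c(c1)OC(c1cc(O[Si](C(C)C)(C(C)C)C(C)C)c(O[Si](C(C)C)(C(C)C)C(C)C)c(CC=C(C)C)c1CC=C(C)C)CC2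
A7 | alternative 3 | 4-{3-[4,5-dihydroxy-2,3-bis(3-methylbut-2-en-1-yl)phenyl]propyl}-6-(2-methylbut-3-en-2-yl)benzene-1,3-diol | C=CC(C)(C)c1cc(CCCc2cc(O)c(O)c(CC=C(C)C)c2CC=C(C)C)c(O)cc1O
A8 | alternative 3 | 4-{3-[2,4-dihydroxy-5-(2-methylbut-3-en-2-yl)phenyl]propylidene}-6-hydroxy-2,3-bis(3-methylbut-2-en-1-yl)cyclohexa-2,5-dien-1-one | C=CC(C)(C)c1cc(CCC=C2C=C(O)C(=O)C(CC=C(C)C)=C2CC=C(C)C)c(O)cc1O
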